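**Retrosynthetic overview**
- The target comes from its 7,4'-bis-MOM ether by acetal cleavage in the last step.
- Ring C is the only ring made (rings A and B are bought as benzenes). It is closed last, at C3–C4, by an enantioselective carbene-catalysed intramolecular crossed benzoin that also sets C3 as R.
- The keto-aldehyde for that closure is cut at O1–C2: Williamson union of a ring A salicylaldehyde with a ring B phenacyl bromide.
- Ring A piece: 2,4,6-trihydroxybenzaldehyde, C-prenylation, 4-O-MOM. Ring B piece: 2,4-dihydroxyacetophenone, C-prenylation, 4-O-MOM, 2-O-methylation, α-bromination.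

Assumption: the SMILES is read as the (3R)-enantiomer (CIP order OH > C4 > C2 > aryl); the hand of the triazolium salt that gives the Si-face attack needed is chosen by trial.

**Step 1**
Reactants: 1 1-(2,4-dihydroxyphenyl)ethan-1-one; 2 1-bromo-3-methylbut-2-ene (prenyl bromide)
Product: 3 1-[2,4-dihydroxy-3-(3-methylbut-2-en-1-yl)phenyl]ethan-1-one
Conditions: KOH (10 % aq.), 0 °C → rt
Reagents that add atoms: none
Why: C-alkylation of the resorcinol-type phenoxide (C-prenylation in water) goes mainly to C3, the carbon between the two oxygens, and gives the 3-prenyl ketone in moderate yield after separation from 5-prenyl and O-prenyl isomers.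

**Step 2**
Reactants: 3 1-[2,4-dihydroxy-3-(3-methylbut-2-en-1-yl)phenyl]ethan-1-one
Product: 4 1-[2-hydroxy-4-(methoxymethoxy)-3-(3-methylbut-2-en-1-yl)phenyl]ethan-1-one
Conditions: MOMCl (1.1 equiv), K2CO3, acetone, rt
Reagents that add atoms: chloromethyl methyl ether, COCCl
Why: Williamson-type MOM protection is selective for the free 4-OH because the 2-OH is held in a hydrogen bond to the acetyl group.

**Step 3**
Reactants: 4 1-[2-hydroxy-4-(methoxymethoxy)-3-(3-methylbut-2-en-1-yl)phenyl]ethan-1-one
Product: 5 1-[2-methoxy-4-(methoxymethoxy)-3-(3-methylbut-2-en-1-yl)phenyl]ethan-1-one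
Conditions: MeI, K2CO3, DMF, 40 °C
Reagents that add atoms: iodomethane, CI
Why: Williamson O-methylation of the remaining chelated phenol fixes the 2-methoxy group while the 4-oxygen stays masked until the end.

**Step 4**
Reactants: 5 1-[2-methoxy-4-(methoxymethoxy)-3-(3-methylbut-2-en-1-yl)phenyl]ethan-1-one
Product: 7 2-bromo-1-[2-methoxy-4-(methoxymethoxy)-3-(3-methylbut-2-en-1-yl)phenyl]ethan-1-one, via trimethylsilyl enol ether 6 (not isolated)
Conditions: LiN(SiMe3)2, Me3SiCl, THF, −78 °C; then NBS, −78 → −40 °C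
Reagents that add atoms: N-bromosuccinimide, O=C1CCC(=O)N1Br; chlorotrimethylsilane, C[Si](C)(C)Cl (its silyl group stays only in 6)
Why: Kinetic enolisation and O-silylation give the silyl enol ether, which NBS brominates at −78 °C (electrophilic α-halogenation of an enol ether) much faster than the prenyl alkene or the ring, and the HBr-free conditions spare MOM and prenyl.

**Step 5**
Reactants: 8 2,4,6-trihydroxybenzaldehyde; 2 1-bromo-3-methylbut-2-ene (prenyl bromide)
Product: 9 2,4,6-trihydroxy-3-(3-methylbut-2-en-1-yl)benzaldehyde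
Conditions: KOH (5 % aq.), 2 (0.9 equiv), 0 °C
Reagents that add atoms: none
Why: C-alkylation of the formylphloroglucinol phenoxide (same C-prenylation as step 1) meets only one kind of free ring carbon (C3 and C5 are equivalent), so the mono-prenyl product is a single regioisomer, obtained in moderate yield beside di- and O-prenylated material.

**Step 6**
Reactants: 9 2,4,6-trihydroxy-3-(3-methylbut-2-en-1-yl)benzaldehyde
Product: 10 2,6-dihydroxy-4-(methoxymethoxy)-3-(3-methylbut-2-en-1-yl)benzaldehyde
Conditions: MOMCl (1.0 equiv), K2CO3, acetone, 0 °C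
Reagents that add atoms: chloromethyl methyl ether, COCCl
Why: Williamson-type MOM protection goes to the 4-OH, the only hydroxyl not hydrogen-bonded to the aldehyde and the most acidic one.

**Step 7**
Reactants: 10 2,6-dihydroxy-4-(methoxymethoxy)-3-(3-methylbut-2-en-1-yl)benzaldehyde; 7 2-bromo-1-[2-methoxy-4-(methoxymethoxy)-3-(3-methylbut-2-en-1-yl)phenyl]ethan-1-one
Product: 11 2-hydroxy-6-{2-[2-methoxy-4-(methoxymethoxy)-3-(3-methylbut-2-en-1-yl)phenyl]-2-oxoethoxy}-4-(methoxymethoxy)-3-(3-methylbut-2-en-1-yl)benzaldehyde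
Conditions: K2CO3 (1.2 equiv), DMF, 0 °C → rt
Reagents that add atoms: none
Why: Williamson ether synthesis (SN2 on the phenacyl bromide) should favour the ortho-hydroxyl next to C5–H, which is less hindered than the one wedged between formyl and prenyl, and mild carbonate at room temperature avoids Rap–Stoermer aldol closure to a benzofuran.

**Step 8**
Reactants: 11 2-hydroxy-6-{2-[2-methoxy-4-(methoxymethoxy)-3-(3-methylbut-2-en-1-yl)phenyl]-2-oxoethoxy}-4-(methoxymethoxy)-3-(3-methylbut-2-en-1-yl)benzaldehyde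
Product: 12 (3R)-3,5-dihydroxy-3-[2-methoxy-4-(methoxymethoxy)-3-(3-methylbut-2-en-1-yl)phenyl]-7-(methoxymethoxy)-6-(3-methylbut-2-en-1-yl)-2,3-dihydro-4H-chromen-4-one
Conditions: cis-2-(pentafluorophenyl)-5a,10b-dihydro-4H,6H-indeno[2,1-b][1,2,4]triazolo[4,3-d][1,4]oxazin-2-ium tetrafluoroborate (15 mol %; a single enantiomer, whichever gives the 3R ketol), iPr2NEt (20 mol %), toluene, 4 Å MS, 30 °C, Ar
Reagents that add atoms: none
Why: Proposed new method: an enantioselective triazolylidene-catalysed intramolecular crossed aldehyde–ketone benzoin on a substrate class not yet shown for it (a 2,6-dioxygenated salicylaldehyde with a free chelated phenol as donor, an electron-rich ortho-methoxyaryl ketone as acceptor), in which the small, electron-poor N-C6F5 carbene adds to the hydrogen-bond-activated formyl group, the neighbouring phenol relays the proton to give the Breslow enaminol, and this acyl anion equivalent attacks the Si face of the tethered ketone in a six-membered, OH···O=C hydrogen-bonded transition state whose other face is blocked by the indane wall, so that the C3–C4 bond and ring C form together and C3 is set as R; the closest known reaction type is the carbene-catalysed enantioselective intramolecular crossed benzoin that gives 3-alkyl-3-hydroxychroman-4-ones from unhindered salicylaldehyde ethers of alkyl ketones.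

**Step 9**
Reactants: 12 (3R)-3,5-dihydroxy-3-[2-methoxy-4-(methoxymethoxy)-3-(3-methylbut-2-en-1-yl)phenyl]-7-(methoxymethoxy)-6-(3-methylbut-2-en-1-yl)-2,3-dihydro-4H-chromen-4-one
Product: 13 (3R)-3,5,7-trihydroxy-3-[4-hydroxy-2-methoxy-3-(3-methylbut-2-en-1-yl)phenyl]-6-(3-methylbut-2-en-1-yl)-2,3-dihydro-4H-chromen-4-one
Conditions: HCl (3 M aq.)/MeOH 1:5, 35 °C
Reagents that add atoms: none
Why: Acid-catalysed acetal solvolysis (MOM cleavage) in methanol under dilute acid frees the 7- and 4'-phenols without cyclising the prenyl groups onto them or ionising the tertiary ketol, and C3, which bears no hydrogen, keeps its R configuration.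

**Compound list**
1 | 1-(2,4-dihydroxyphenyl)ethan-1-one | CC(=O)c1ccc(O)cc1O | starting material
2 | 1-bromo-3-methylbut-2-ene (prenyl bromide) | CC(C)=CCBr | starting material
3 | 1-[2,4-dihydroxy-3-(3-methylbut-2-en-1-yl)phenyl]ethan-1-one | CC(=O)c1ccc(O)c(CC=C(C)C)c1O | intermediate
4 | 1-[2-hydroxy-4-(methoxymethoxy)-3-(3-methylbut-2-en-1-yl)phenyl]ethan-1-one | CC(=O)c1ccc(OCOC)c(CC=C(C)C)c1O | intermediate
5 | 1-[2-methoxy-4-(methoxymethoxy)-3-(3-methylbut-2-en-1-yl)phenyl]ethan-1-one | CC(=O)c1ccc(OCOC)c(CC=C(C)C)c1OC | intermediate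
6 | ({1-[2-methoxy-4-(methoxymethoxy)-3-(3-methylbut-2-en-1-yl)phenyl]ethenyl}oxy)trimethylsilane, not isolated | C=C(O[Si](C)(C)C)c1ccc(OCOC)c(CC=C(C)C)c1OC | intermediate
7 | 2-bromo-1-[2-methoxy-4-(methoxymethoxy)-3-(3-methylbut-2-en-1-yl)phenyl]ethan-1-one | BrCC(=O)c1ccc(OCOC)c(CC=C(C)C)c1OC | intermediate
8 | 2,4,6-trihydroxybenzaldehyde | O=Cc1c(O)cc(O)cc1O | starting material
9 | 2,4,6-trihydroxy-3-(3-methylbut-2-en-1-yl)benzaldehyde | O=Cc1c(O)cc(O)c(CC=C(C)C)c1O | intermediate
10 | 2,6-dihydroxy-4-(methoxymethoxy)-3-(3-methylbut-2-en-1-yl)benzaldehyde | O=Cc1c(O)cc(OCOC)c(CC=C(C)C)c1O | intermediate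
11 | 2-hydroxy-6-{2-[2-methoxy-4-(methoxymethoxy)-3-(3-methylbut-2-en-1-yl)phenyl]-2-oxoethoxy}-4-(methoxymethoxy)-3-(3-methylbut-2-en-1-yl)benzaldehyde | O=Cc1c(OCC(=O)c2ccc(OCOC)c(CC=C(C)C)c2OC)cc(OCOC)c(CC=C(C)C)c1O | intermediate
12 | (3R)-3,5-dihydroxy-3-[2-methoxy-4-(methoxymethoxy)-3-(3-methylbut-2-en-1-yl)phenyl]-7-(methoxymethoxy)-6-(3-methylbut-2-en-1-yl)-2,3-dihydro-4H-chromen-4-one | COc1c([C@@]2(O)COc3cc(OCOC)c(CC=C(C)C)c(O)c3C2=O)ccc(OCOC)c1CC=C(C)C | intermediate
13 | (3R)-3,5,7-trihydroxy-3-[4-hydroxy-2-methoxy-3-(3-methylbut-2-en-1-yl)phenyl]-6-(3-methylbut-2-en-1-yl)-2,3-dihydro-4H-chromen-4-one | COc1c([C@@]2(O)COc3cc(O)c(CC=C(C)C)c(O)c3C2=O)ccc(O)c1CC=C(C)C | target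

**Step count and risks**
Total steps: 9. Longest linear sequence: 7 (steps 1, 2, 3, 4, 7, 8, 9).

The three steps most likely to fail:

(a) Step 8, the proposed new benzoin closure. The formyl group sits between two ortho oxygens and on an electron-rich ring, so the carbene may add slowly. The aryl ketone acceptor is hindered, base can divert 11 into a 2-aroylbenzofuran by aldol closure, and the level and sense of induction are untested. The fallback uses known chemistry, sets out from 11 and comes back at 12. Ring C is closed without enantiocontrol by the established thiazolium-catalysed aldehyde–ketone benzoin cyclisation (3-ethyl-5-(2-hydroxyethyl)-4-methylthiazolium bromide 20 mol %, Et3N, t-BuOH, 40 °C). This gives racemic 3,5-dihydroxy-3-[2-methoxy-4-(methoxymethoxy)-3-(3-methylbut-2-en-1-yl)phenyl]-7-(methoxymethoxy)-6-(3-methylbut-2-en-1-yl)-2,3-dihydro-4H-chromen-4-one F1, which is resolved by preparative supercritical-fluid chromatography on an amylose tris(3,5-dimethylphenylcarbamate) phase. The (R)-enantiomer is 12; the (3S)-3,5-dihydroxy-3-[2-methoxy-4-(methoxymethoxy)-3-(3-methylbut-2-en-1-yl)phenyl]-7-(methoxymethoxy)-6-(3-methylbut-2-en-1-yl)-2,3-dihydro-4H-chromen-4-one F2 is set aside.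

(b) Step 7, the union. The two ortho-hydroxyls of 10 may not differ enough, and carbonate can start the Rap–Stoermer aldol of the product. The fallback joins the fragments under neutral Mitsunobu conditions; it sets out from 7 and comes back at 11. Heating 7 with HCO2Na in EtOH–H2O at 70 °C gives 2-[2-methoxy-4-(methoxymethoxy)-3-(3-methylbut-2-en-1-yl)phenyl]-2-oxoethyl formate F3, which is hydrolysed in the same flask to 2-hydroxy-1-[2-methoxy-4-(methoxymethoxy)-3-(3-methylbut-2-en-1-yl)phenyl]ethan-1-one F4. F4 is then coupled with 10 (PPh3, DIAD, THF, 0 °C), where the bulky oxyphosphonium partner is expected to discriminate the hindered hydroxyl more sharply and no base is present, to give 11.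

(c) Step 5, the direct C-prenylation. Yield is modest and O- and di-prenylation compete. The fallback moves the prenyl group in by an O-alkylation and sigmatropic relay; it sets out from 8 and comes back at 10, bypassing 9. MOMCl (1.0 equiv) with iPr2NEt in CH2Cl2 at 0 °C gives 2,6-dihydroxy-4-(methoxymethoxy)benzaldehyde F5. Prenyl bromide 2 with K2CO3 in acetone gives the mono-ether 2-hydroxy-4-(methoxymethoxy)-6-[(3-methylbut-2-en-1-yl)oxy]benzaldehyde F6. Heating F6 in N,N-diethylaniline at 200 °C brings about the para-Claisen–Cope rearrangement, which carries the prenyl group to the carbon para to the ether oxygen and gives 10.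

**Further compounds**
F1 | step 8 | racemic 3,5-dihydroxy-3-[2-methoxy-4-(methoxymethoxy)-3-(3-methylbut-2-en-1-yl)phenyl]-7-(methoxymethoxy)-6-(3-methylbut-2-en-1-yl)-2,3-dihydro-4H-chromen-4-one | COc1c(C2(O)COc3cc(OCOC)c(CC=C(C)C)c(O)c3C2=O)ccc(OCOC)c1CC=C(C)C
F2 | step 8 | (3S)-3,5-dihydroxy-3-[2-methoxy-4-(methoxymethoxy)-3-(3-methylbut-2-en-1-yl)phenyl]-7-(methoxymethoxy)-6-(3-methylbut-2-en-1-yl)-2,3-dihydro-4H-chromen-4-one | COc1c([C@]2(O)COc3cc(OCOC)c(CC=C(C)C)c(O)c3C2=O)ccc(OCOC)c1CC=C(C)C
F3 | step 7 | 2-[2-methoxy-4-(methoxymethoxy)-3-(3-methylbut-2-en-1-yl)phenyl]-2-oxoethyl formate | O=COCC(=O)c1ccc(OCOC)c(CC=C(C)C)c1OC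
F4 | step 7 | 2-hydroxy-1-[2-methoxy-4-(methoxymethoxy)-3-(3-methylbut-2-en-1-yl)phenyl]ethan-1-one | OCC(=O)c1ccc(OCOC)c(CC=C(C)C)c1OC
F5 | step 5 | 2,6-dihydroxy-4-(methoxymethoxy)benzaldehyde | O=Cc1c(O)cc(OCOC)cc1O
F6 | step 5 | 2-hydroxy-4-(methoxymethoxy)-6-[(3-methylbut-2-en-1-yl)oxy]benzaldehyde | O=Cc1c(O)cc(OCOC)cc1OCC=C(C)C
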